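You charge 0.0050 M of free monomer against 100 µM of initiator and 0.500 mM of transfer agent, in two flasks that differ in temperature.

- south-east: free monomer 0.0050 M; transfer agent 0.500 mM; initiator 100 µM; temperature 115 °C; time 12 min
- east: free monomer 0.0050 M; transfer agent 0.500 mM; initiator 100 µM; temperature 90 °C; time 12 min

    free monomer + initiator → living end + monomer in chains (k1 = 31 M⁻¹ s⁻¹, Ea1 = 45.0 kJ mol⁻¹)
    free monomer + living end → monomer in chains + living end, rate k2*[living end]*[free monomer] (k2 = 74 M⁻¹ s⁻¹, Ea2 = 40.0 kJ mol⁻¹)
    living end + transfer agent → dead chain (k3 = 11 M⁻¹ s⁻¹, Ea3 = 64.0 kJ mol⁻¹)
    free monomer + initiator → spent initiator (k4 = 1.2 M⁻¹ s⁻¹, Ea4 = 67.0 kJ mol⁻¹)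
    (constants at 90 °C)

- the flask that comes out highest in amount of monomer in chains, in percent of the free monomer charged, or "all alike" when all lie within 1.5 percentage points (south-east / east / all alike)
- monomer in chains at the end, in percent of the free monomer charged, south-east
- monomer in chains at the end, in percent of the free monomer charged, east

- the list of constants is for 90 °C, to be carried to other temperatures by the activation energies

My own reckoning:

1. In east, a living end lasts 3.03 min, and initiator lasts about 6.21 s, which is shorter than the life of a living end. So I count each initiator as one living end from the start.

2. Divide the growth rate by the death rate. [living end] cancels and time drops out, leaving a rule: the fraction of free monomer left equals the fraction of transfer agent left, raised to a power.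

3. That power is the growth constant over the death constant: in east 6.73, the growth-to-death ratio, a selectivity factor.

4. Once the ends are dead, transfer agent stands at 80.0% of charge, so east has a ceiling of 77.7% in chains.

5. Death speeds up 3.9-fold in south-east, and growth by that factor to the power of its activation energy over death's. The ratio drops to 4.03, lower, and the south-east ceiling is 59.3%.

6. Turn it round. With equal charges and the living ends of both flasks dead, south-east could lead only on a higher ratio, which needs growth's activation energy above death's; here it lies 24.0 kJ mol⁻¹ below. A lead for south-east on speed, or all alike within 1.5 percentage points, asks east to stop well short of its 77.7% ceiling, yet 12 min is 3.96 end lifetimes in east, longer than one. I commit to east, a little under its ceiling.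

The forecast gives east, with 57.6% for south-east and 75.4% for east, below my ceilings: “so south-east dies out completely with a lower conversion and east finishes well ahead”.

The flask gives east, 75.4% against 57.6% in south-east, higher, and the forecast stands. Left 120 min, east holds 76.7% in chains and south-east 57.6%. Raise the 81% of transfer agent left in south-east to the power 4.03 and you get 42.8% of free monomer; the flask holds 42%.

Now take the neighbour like south-east with 3.0 × 10⁻⁴ M of transfer agent. The same ratio gives a ceiling of 80.5%, and the computed flask gives 78.4%.

(The numbers are those of an exercise.)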